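Of the 4 questions on this flask, the two on product and intermediate reduce to one ratio of charges.

    substrate → intermediate (k1 = 4.07 × 10⁻⁴ s⁻¹)
    coupling partner + intermediate → product (k2 = 1.37 × 10⁻⁴ L mol⁻¹ s⁻¹)

substrate 2.1 M; coupling partner 1.47 M; time 8.0 d

1. at 8.0 d, what has stopped the reaction, if anything has (forward and back rates have come level / it is still moving / all of the substrate has reacted)
2. conversion of substrate at 8.0 d
3. amount of product at 8.0 d, in percent of the substrate charged
4. amount of intermediate at 8.0 d, in percent of the substrate charged

- the reaction counts as stopped when no species that holds the substrate changes by six tenths of a point or more over the second half of the time
- run time (flask): 8.0 d

The first concern before a repeat is which given numbers must be known well. The constant of the first step gives the substrate a half-life of 0.47 h, far shorter than the run of 8.0 d, so a modest error in it moves the early hours and hardly touches the end. The second constant is similarly placed, since the intermediate's half-life by that step, with coupling partner as charged, is 0.96 h, and the same comparisons make the length of the run a minor matter. The charges need the care, since the coupling partner is charged below the substrate in this flask and an error in either passes straight into the yields.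

Dividing the rate at which product appears by the rate at which coupling partner disappears removes time and the constants, as both rates are the same term, and leaves one: each product costs one coupling partner and one substrate. The ceiling share is therefore 70.0%, the smaller charge divided by the substrate charge. With 1.47 M against 2.1 M, the coupling partner is the limiting reagent in this flask. For this flask the reckoning commits to a conversion of 100%, since the first step needs no coupling partner and the substrate's half-life is far shorter than the run, with product at the ceiling and 30.0% stranded as intermediate.

The forecast gave all of the substrate has reacted, with conversion 100%, product 70% and intermediate 30%, the coupling partner being judged as “therefore the limiting reagent”.

The simulated flask gives all of the substrate has reacted, with conversion 100%, product 70.0% and intermediate 30.0%. At 0.800 d this flask already reads product 69.9% with coupling partner at 0.0994% of its own charge, so the ceiling of 70.0% is the level to watch for in the early readings, and at 80.0 d product still reads 70.0%. In the neighbour charged with 0.37 M of coupling partner, the ceiling scales down to 17.6%, leaving 82.4% as intermediate. That flask gives product 17.6% and intermediate 82.4% at 8.00 d.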